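Assumption: fermentation-derived (R)-(−)-mevalonolactone is taken as the inexpensive chiral feedstock. Target numbering runs from C1 (CO2H) to C21. The target is (3R,5R), with the side chain and CH2CO2H cis on the dioxolane.

## Retrosynthetic overview
1. C14=C15 is made last by Julia–Kocienski olefination of a dioxolane sulfone acid with (2E,4E)-heptadienal, so the triene never meets O2, light or diimide.
2. C5–C6 comes from alkynyl transfer from aluminium to bicyclic peroxyketal 5. The CH2CH2O–Al arm delivers the group with retention, which places the chain cis to the future CH2CO2H.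
3. Both peroxide C–O bonds come from photochemical aerobic perhydration of carbinol 4, followed by invertive 5-exo-tet opening of its oxetane.
4. Ring order: the oxetane is formed first. The dioxolane and oxane are then formed together as bicycle 5, and the oxane is opened afterwards.
5. (R)-Mevalonolactone is the only source of chirality. Its carbinol carbon becomes C3 (inverted once), and C3 then controls C5.

## Route

**Step 1**
Reactants: 1, (R)-mevalonolactone
Product: 2, (3R)-3,5-dihydroxy-N-methoxy-N,3-dimethylpentanamide
Conditions: MeNH(OMe)·HCl (3 equiv), i-PrMgCl (6 equiv), THF, −20 → 0 °C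
Reagents that add atoms: N,O-dimethylhydroxylamine hydrochloride, CNOC.Cl
Why: Weinreb aminolysis of the lactone frees the primary alcohol and turns the carbonyl (future C5) into a mono-addition acceptor, leaving the stereocentre untouched.

**Step 2**
Reactants: 2
Product: 3, N-methoxy-N-methyl-2-[(2R)-2-methyloxetan-2-yl]acetamide
Conditions: TsCl (1.05 equiv), Et3N, cat. Me3N·HCl, CH2Cl2, 0 °C; then KOt-Bu (1.2 equiv), THF, 0 °C (telescoped)
Reagents that add atoms: none
Why: Selective primary tosylation and 4-exo-tet Williamson closure by the tertiary alkoxide keep the C–O bond of the stereocentre, so configuration is retained.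

**Step 3**
Reactants: 3
Product: 4, 1-[(2R)-2-methyloxetan-2-yl]propan-2-ol (about 1:1 at the carbinol carbon, which is erased in step 4)
Conditions: MeMgBr (1.3 equiv), THF, −20 °C; then MeOH, NaBH4, 0 °C (one pot)
Reagents that add atoms: methylmagnesium bromide, C[Mg]Br
Why: Weinreb ketone synthesis installs the C5 methyl, and in-situ borohydride reduction stores the two hydrogens that will convert O2 into the peroxide; oxetanes tolerate Grignard reagents at low temperature.

**Step 4 (key step)**
Reactants: 4
Product: 5, (1S,5S)-1,5-dimethyl-2,6,7-trioxabicyclo[3.2.1]octane (C1 = future C5, C5 = future C3, C8H2 = future C4, O2–C3H2–C4H2 = future C1/C2 arm); kept as a dried toluene solution and never concentrated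
Conditions: O2 (1 atm), 2-tert-butylanthraquinone (5 mol %), MeCN (0.5 M), 405 nm LED, 10 °C; then in the dark Yb(OTf)3 (10 mol %), 4 Å MS, 0 °C → rt
Reagents that add atoms: dioxygen, O=O
Why: Proposed new method: triplet anthraquinone abstracts the weak, hydridic carbinol C–H, the ketyl radical traps O2 (forming the C5–O bond), and H-return from the semiquinone gives the α-hydroxy-hydroperoxide (ketone·H2O2 adduct) without handling H2O2; on adding the Lewis acid, the terminal peroxide oxygen opens the activated oxetane at its tertiary carbon by 5-exo-tet backside attack, which inverts the bought centre to the target C3 configuration, and the released primary alcohol closes the peroxyketal, whose bridgehead configuration is fixed by the bicycle; the closest known chemistry is photosensitised aerobic oxidation of secondary alcohols that co-produces H2O2 (anthraquinone-process type) and acid-catalysed perhydrolysis of 2,2-disubstituted oxetanes with inversion.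

**Step 5**
Reactants: 6, non-8-yn-1-ol
Product: 7, 5-(non-8-yn-1-ylsulfanyl)-1-phenyl-1H-tetrazole
Conditions: 1-phenyl-1H-tetrazole-5-thiol, PPh3, DIAD, THF, 0 °C → rt
Reagents that add atoms: 1-phenyl-1H-tetrazole-5-thiol, Sc1nnnn1-c1ccccc1
Why: Mitsunobu thioetherification installs the future Julia–Kocienski handle, so the chain needs no protecting group.

**Step 6**
Reactants: 5; 7
Product: 8, 2-[(3S,5S)-3,5-dimethyl-5-{9-[(1-phenyl-1H-tetrazol-5-yl)sulfanyl]non-1-yn-1-yl}-1,2-dioxolan-3-yl]ethan-1-ol (alkynyl chain cis to CH2CH2OH, the two methyls cis; the descriptors differ from the target only through CIP priorities)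
Conditions: 7 (2.5 equiv), AlMe3 (2.4 equiv), Et3N (10 mol %), toluene, 60 °C; then 5, toluene/CH2Cl2, −78 → −20 °C; Rochelle salt work-up (excess 7 recovered)
Reagents that add atoms: none
Why: Proposed new method: the alkynyl-dimethylalane binds the more basic ether oxygen O2 rather than the peroxide oxygens and ionises C1–O2 to a dioxolanyl peroxycarbenium ion, while the resulting aluminate stays tethered on the CH2CH2O arm and hands its alkynyl group to the same face (SNi-type retention), so C3 dictates C5 with the chain cis to the arm; the closest known chemistry is retentive aryl- and alkynylalane opening of 6,8-dioxabicyclo[3.2.1]octane ketals (1,6-anhydro sugars), Lewis-acid displacement of 3-alkoxy-1,2-dioxolanes via peroxycarbenium ions, and organoalane C-alkylation of trioxane lactol derivatives with the O–O bond intact.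

**Step 7**
Reactants: 8
Product: 9, 2-[(3S,5R)-3,5-dimethyl-5-{9-[(1-phenyl-1H-tetrazol-5-yl)sulfanyl]nonyl}-1,2-dioxolan-3-yl]ethan-1-ol
Conditions: 2-nitrobenzenesulfonylhydrazide (15–20 equiv, in portions), Et3N, CH2Cl2, rt
Reagents that add atoms: none
Why: Diimide reduction (concerted syn H2 transfer, alkyne → alkene → alkane) saturates C6–C7 without touching the O–O bond, thioether or tetrazole, and changes no stereocentre.

**Step 8**
Reactants: 9
Product: 10, 2-[(3R,5R)-3,5-dimethyl-5-{9-[(1-phenyl-1H-tetrazol-5-yl)sulfonyl]nonyl}-1,2-dioxolan-3-yl]acetic acid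
Conditions: H5IO6 (6 equiv), CrO3 (2 mol %), wet MeCN, 0 °C
Reagents that add atoms: periodic acid, OI(=O)(O)(O)(O)O; water, O
Why: Cr(VI)-catalysed periodate oxidation takes the primary alcohol to the acid and the sulfide to the sulfone in one operation, and the fully substituted dialkyl peroxide is inert to oxidants.

**Step 9**
Reactants: 10; 11, (2E,4E)-hepta-2,4-dienal
Product: 12, target, 2-[(3R,5R)-5-[(9E,11E,13E)-hexadeca-9,11,13-trien-1-yl]-3,5-dimethyl-1,2-dioxolan-3-yl]acetic acid
Conditions: KHMDS (2.2 equiv), DME, −60 °C; then 11 (1.5 equiv), −60 °C → rt; pH 4 work-up, exclusion of light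
Reagents that add atoms: none
Why: Julia–Kocienski olefination of an unbranched alkyl PT-sulfone with an enal is the E-selective pairing for C14=C15; the carboxylate protects C2–H from E1cB loss of peroxide, and the tertiary peroxide has no α-H for base-induced cleavage.

## Compound list
| No. | Name | SMILES | Role |
|---|---|---|---|
| 1 | (R)-mevalonolactone | `C[C@@]1(O)CCOC(=O)C1` | starting material |
| 2 | (3R)-3,5-dihydroxy-N-methoxy-N,3-dimethylpentanamide | `CON(C)C(=O)C[C@](C)(O)CCO` | intermediate |
| 3 | N-methoxy-N-methyl-2-[(2R)-2-methyloxetan-2-yl]acetamide | `CON(C)C(=O)C[C@@]1(C)CCO1` | intermediate |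
| 4 | 1-[(2R)-2-methyloxetan-2-yl]propan-2-ol | `CC(O)C[C@@]1(C)CCO1` | intermediate |
| 5 | (1S,5S)-1,5-dimethyl-2,6,7-trioxabicyclo[3.2.1]octane | `C[C@]12OO[C@](C)(C1)CCO2` | intermediate |
| 6 | non-8-yn-1-ol | `C#CCCCCCCCO` | starting material |
| 7 | 5-(non-8-yn-1-ylsulfanyl)-1-phenyl-1H-tetrazole | `C#CCCCCCCCSc1nnnn1-c1ccccc1` | intermediate |
| 8 | (3S,5S)-alkynyl dioxolane ethanol | `c1ccccc1-n1nnnc1SCCCCCCCC#C[C@]1(C)C[C@](C)(CCO)OO1` | intermediate |
| 9 | (3S,5R)-saturated dioxolane ethanol | `c1ccccc1-n1nnnc1SCCCCCCCCC[C@]1(C)C[C@](C)(CCO)OO1` | intermediate |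
| 10 | (3R,5R)-sulfone acid | `c1ccccc1-n1nnnc1S(=O)(=O)CCCCCCCCC[C@]1(C)C[C@](C)(CC(=O)O)OO1` | intermediate |
| 11 | (2E,4E)-hepta-2,4-dienal | `CC/C=C/C=C/C=O` | starting material |
| 12 | target acid | `CC/C=C/C=C/C=C/CCCCCCCC[C@]1(C)C[C@](C)(CC(=O)O)OO1` | target |

## Step count and risks
Total steps: 9. Longest linear sequence: 8 (steps 1–4 and 6–9).

**Steps most likely to fail**
1. **Step 4 (new).**
   - Risks: only about one equivalent of peroxide is generated, H-abstraction can compete at the oxetane α-C–H, and partial SN1 opening would erode ee.
   - Fallback (known chemistry): stop step 3 at the methyl ketone and open the oxetane with pre-formed anhydrous ethereal H2O2 and catalytic TMSOTf, which is the established invertive perhydrolysis. Then close 5 by acid-catalysed peroxyketalisation.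
2. **Step 6 (new).**
   - Risks: ionisation of the C–OO bond instead of the C–O bond, attack of the alane on the O–O bond, or loss of facial control.
   - Fallback (known chemistry): ionise 5 with TiCl4 or SnCl4 and trap the peroxycarbenium ion with external allyltrimethylsilane, a Sakurai-type displacement established for 3-alkoxy-1,2-dioxolanes. Separate the C5 epimers, then extend by cross-metathesis with oct-7-enyl PT sulfide and diimide reduction.
3. **Step 7.**
   - Risk: the reduction may stall at the alkene next to the quaternary C5.
   - Fallback: move the unsaturation away from C5. Transfer an allyl group from aluminium in step 6, build the chain by cross-metathesis at C7=C8, and reduce that unhindered alkene with diimide.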